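**Retrosynthetic overview**
1. Target 14 ⇒ (R)-diol 10 + palmitic acid. The last step is an anodically triggered, stereoinvertive 1,2-indolyl shift that forms the C3–C(stereocenter) bond and installs the ester.
2. Diol 10 ⇒ 5-prenylindole 3 + (R)-epoxy alcohol 7, by C3-alkylation at the terminal epoxide carbon.
3. Epoxy alcohol 7 ⇒ methyl (R)-glycidate 4 + 2 MeMgCl; the only stereocenter is bought here.
4. 5-Prenylindole 3 ⇒ 5-bromoindole 1 + prenylstannane 2 (Stille coupling).
5. Rings: the indole and the oxirane are bought; the only ring made is the transient cyclopropane of 13, formed and opened again in the last step.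

Assumption: the target SMILES is read as the (S) ester, and methyl (R)-glycidate (the enantiomer made from L-serine) is taken as a purchasable building block.

**Step 1**
Reactants: 1 5-bromo-1H-indole; 2 tributyl(3-methylbut-2-en-1-yl)stannane
Product: 3 5-(3-methylbut-2-en-1-yl)-1H-indole
Conditions: Pd(PPh3)4 (5 mol%), DMF, 100 °C, 16 h
Reagents that add atoms: tributyl(3-methylbut-2-en-1-yl)stannane, CC(C)=CC[Sn](CCCC)(CCCC)CCCC
Why: Stille cross-coupling, in which zerovalent palladium inserts into the C5–Br bond, the allylstannane transmetalates and reductive elimination at the unsubstituted allyl terminus gives the linear prenyl arene; the free N–H is tolerated and no stereocenter is involved.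

**Step 2**
Reactants: 4 methyl (2R)-oxirane-2-carboxylate; 5 methylmagnesium chloride
Product: 7 2-[(2R)-oxiran-2-yl]propan-2-ol, via 1-[(2R)-oxiran-2-yl]ethan-1-one 6 (not isolated)
Conditions: MeMgCl (2.2 equiv), THF, −78 → −20 °C; Na2SO4·10H2O quench, filter, short-path distillation
Reagents that add atoms: methylmagnesium chloride, C[Mg]Cl
Why: Double Grignard addition to the ester (through ketone 6) is much faster at −78 °C than opening of the oxirane, and the bought stereocenter is not a reacting centre, so its (R) configuration is carried over unchanged.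

**Step 3**
Reactants: 3 5-(3-methylbut-2-en-1-yl)-1H-indole; 7 2-[(2R)-oxiran-2-yl]propan-2-ol
Product: 10 (2R)-3-methyl-1-[5-(3-methylbut-2-en-1-yl)-1H-indol-3-yl]butane-2,3-diol, via indol-1-ylmagnesium bromide 8 (not isolated), via bromomagnesium epoxy alkoxide 9 (not isolated)
Conditions: EtMgBr (2.2 equiv), CH2Cl2/Et2O, 0 °C; then 7 (1.2 equiv), −20 °C → rt, 16 h; aqueous work-up
Reagents that add atoms: none
Why: C3-alkylation of an indolylmagnesium halide by an epoxide (Friedel–Crafts-type epoxide opening), where the magnesium alkoxide chelates and activates the oxirane oxygen and C3 attacks the unhindered terminal CH2 (the distal carbon of a 2,3-epoxy alcohol), so the C–O bond at the stereocenter is untouched and (R) is retained.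

**Step 4**
Reactants: 10 (2R)-3-methyl-1-[5-(3-methylbut-2-en-1-yl)-1H-indol-3-yl]butane-2,3-diol; 11 hexadecanoic acid
Product: 14 (2S)-3-hydroxy-3-methyl-2-[5-(3-methylbut-2-en-1-yl)-1H-indol-3-yl]butyl hexadecanoate, via alkoxyphosphonium triflate 12 (not isolated), via spirocyclopropane 3H-indole 13 (not isolated)
Conditions: (4-MeOC6H4)3P (1.2 equiv), 2,6-lutidinium triflate (2 equiv), CH2Cl2, undivided cell, graphite anode, Pt cathode, +0.85 V vs SCE, 2.4 F/mol, 0 °C → rt, run until no phosphine remains; then 11 (3 equiv), 40 °C, 6 h
Reagents that add atoms: hexadecanoic acid, CCCCCCCCCCCCCCCC(=O)O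
Why: Proposed new method: anodic two-electron oxidation of the triarylphosphine (expected to oxidise near +0.8 V vs SCE, below the 3-alkylindole near +1.1 V) in the presence of 10 gives alkoxyphosphonium ion 12 at the less hindered secondary hydroxyl while protons are reduced to H2 at the cathode; indole C3 then displaces the phosphine oxide from the back side (3-exo-tet aryl participation, inversion at the carbinol carbon), forming the new C3–C bond in spirocyclopropane 13; palmitic acid protonates the indolenine nitrogen and palmitate opens the cyclopropane by SN2 attack at the unsubstituted CH2 (the substituted carbon is neopentyl-like and inductively deactivated by the adjacent carbinol, as at C2 of a 2,3-epoxy alcohol), which re-aromatises the indole, leaves the new bond untouched and gives the (S) ester; the closest known reaction types are the electrochemical Mitsunobu-type substitution of alcohols through anodically generated alkoxytriarylphosphonium ions and the spirocyclopropanation of tryptophyl sulfonates with acid-mediated reopening (a phenonium-type 1,2-aryl shift), which have not been combined into a stereospecific 1,2-indolyl shift with carboxylate capture.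

**Compound list**
1 | 5-bromo-1H-indole | Brc1ccc2[nH]ccc2c1 | starting material
2 | tributyl(3-methylbut-2-en-1-yl)stannane | CC(C)=CC[Sn](CCCC)(CCCC)CCCC | starting material
3 | 5-(3-methylbut-2-en-1-yl)-1H-indole | CC(C)=CCc1ccc2[nH]ccc2c1 | intermediate
4 | methyl (2R)-oxirane-2-carboxylate (methyl (R)-glycidate) | COC(=O)[C@H]1CO1 | starting material
5 | methylmagnesium chloride | C[Mg]Cl | starting material
6 | 1-[(2R)-oxiran-2-yl]ethan-1-one | CC(=O)[C@H]1CO1 | intermediate (not isolated)
7 | 2-[(2R)-oxiran-2-yl]propan-2-ol | CC(C)(O)[C@H]1CO1 | intermediate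
8 | [5-(3-methylbut-2-en-1-yl)indol-1-yl]magnesium bromide | CC(C)=CCc1ccc2n([Mg]Br)ccc2c1 | intermediate (not isolated)
9 | bromomagnesium 2-[(2R)-oxiran-2-yl]propan-2-olate | CC(C)(O[Mg]Br)[C@H]1CO1 | intermediate (not isolated)
10 | (2R)-3-methyl-1-[5-(3-methylbut-2-en-1-yl)-1H-indol-3-yl]butane-2,3-diol | CC(C)=CCc1ccc2[nH]cc(C[C@@H](O)C(C)(C)O)c2c1 | intermediate
11 | hexadecanoic acid (palmitic acid) | CCCCCCCCCCCCCCCC(=O)O | starting material
12 | {[(2R)-3-hydroxy-3-methyl-1-[5-(3-methylbut-2-en-1-yl)-1H-indol-3-yl]butan-2-yl]oxy}tris(4-methoxyphenyl)phosphonium triflate | CC(C)=CCc1ccc2[nH]cc(C[C@@H](O[P+](c3ccc(OC)cc3)(c3ccc(OC)cc3)c3ccc(OC)cc3)C(C)(C)O)c2c1.[O-]S(=O)(=O)C(F)(F)F | intermediate (not isolated)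
13 | 2-[(2R)-5'-(3-methylbut-2-en-1-yl)spiro[cyclopropane-1,3'-indol]-2-yl]propan-2-ol (both epimers at the spiro carbon) | CC(C)(O)[C@@H]1CC12C=Nc3ccc(CC=C(C)C)cc23 | intermediate (not isolated)
14 | (2S)-3-hydroxy-3-methyl-2-[5-(3-methylbut-2-en-1-yl)-1H-indol-3-yl]butyl hexadecanoate | CCCCCCCCCCCCCCCC(=O)OC[C@H](c1c[nH]c2ccc(CC=C(C)C)cc12)C(C)(C)O | target

**Totals**
Total steps: 4 (two one-step branches, their union, and the final step).
Longest linear sequence: 3 steps (1 → 3 → 10 → 14, or 4 → 7 → 10 → 14).

**Steps most likely to fail**

Step 4 (the new step). The risks are: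
- competing anodic oxidation of the indole;
- interference by the neighbouring tertiary hydroxyl, either as a cyclic dioxaphosphorane that collapses to an epoxide or as a pinacol-type methyl shift;
- elimination of the phosphonium to a 3-vinylindole;
- leftover phosphine opening the protonated cyclopropane;
- partial opening at the substituted carbon, which gives the unrearranged secondary ester.

The fallback uses known chemistry, sets out from 10 and comes back at 14. The secondary hydroxyl is mesylated selectively (MsCl, 2,4,6-collidine, CH2Cl2, −20 °C) to give (2R)-3-hydroxy-3-methyl-1-[5-(3-methylbut-2-en-1-yl)-1H-indol-3-yl]butan-2-yl methanesulfonate F1. KOtBu (1.05 equiv, THF, −40 → 0 °C) removes only the indole N–H, and C3 closes onto the sulfonate carbon with inversion, the established base-mediated spirocyclisation of tryptophyl sulfonates. This gives 13, now isolated. Warming 13 with 11 in toluene at 50 °C, the known acid-mediated opening of spirocyclopropyl 3H-indoles by carboxylic acids, gives 14.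

Step 3. The risks are N-alkylation, bromohydrin formation, Payne-type isomerisation of alkoxide 9, and loss of volatile 7. The fallback sets out from 3 and 4 and comes back at 10. It opens the epoxide while it is still ester-activated and builds the carbinol afterwards. Sc(OTf)3 (10 mol%, CH2Cl2, 0 °C → rt) catalyses Friedel–Crafts opening of 4 at its CH2 by 3, giving methyl (2R)-2-hydroxy-3-[5-(3-methylbut-2-en-1-yl)-1H-indol-3-yl]propanoate F2. MeMgCl (5 equiv, THF, 0 °C) then converts the ester into the dimethyl carbinol 10. This also bypasses 7 if step 2 gives trouble.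

Step 1. The risks are coupling at the substituted allyl terminus (the reverse-prenyl isomer), slow oxidative addition into the electron-rich bromoindole, and tin residues. The fallback sets out from 1 and comes back at 3, with the polarity of the coupling reversed. Miyaura borylation (B2pin2, PdCl2(dppf), KOAc, dioxane, 90 °C) gives 5-(4,4,5,5-tetramethyl-1,3,2-dioxaborolan-2-yl)-1H-indole F3. Suzuki–Miyaura allylation with 1-bromo-3-methylbut-2-ene (Pd(PPh3)4, K2CO3, THF/H2O, 60 °C) then delivers the aryl group to the unsubstituted end of the prenyl palladium intermediate and gives 3.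

**Further compounds**
F1 | step 4 | (2R)-3-hydroxy-3-methyl-1-[5-(3-methylbut-2-en-1-yl)-1H-indol-3-yl]butan-2-yl methanesulfonate | CC(C)=CCc1ccc2[nH]cc(C[C@@H](OS(C)(=O)=O)C(C)(C)O)c2c1
F2 | step 3 | methyl (2R)-2-hydroxy-3-[5-(3-methylbut-2-en-1-yl)-1H-indol-3-yl]propanoate | COC(=O)[C@H](O)Cc1c[nH]c2ccc(CC=C(C)C)cc12
F3 | step 1 | 5-(4,4,5,5-tetramethyl-1,3,2-dioxaborolan-2-yl)-1H-indole | CC1(C)OB(OC1(C)C)c1ccc2[nH]ccc2c1
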